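## Retrosynthetic overview

1. The target comes from its bis-silyl ether; ring C is closed last through the O1–C2 bond by a 6-endo oxa-Michael addition of the 2'-phenol of an α-methylene deoxybenzoin, with enantioselective protonation of the resulting enolate at C3 (sets 3R).
2. The α-methylene deoxybenzoin comes from a deoxybenzoin plus formaldehyde (C2); the 2'-OH stays masked as a PMB ether until just before ring closure.
3. The deoxybenzoin comes from a ring A acetophenone and a ring B aryl bromide by Pd-catalysed ketone α-arylation.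
4. The ring B bromide comes from 5-bromosalicylaldehyde and 3-chloro-3-methylbut-1-yne (propargyl ether, Baeyer–Villiger for the 8-oxygen, Claisen/electrocyclisation).
5. Ring order: the pyran ring of the chromene first, the chromanone ring C last.

Assumption: catalyst Q is the N-[3,5-bis(trifluoromethyl)phenyl]squaramide of 9-amino-9-deoxy-epi-quinine or 9-amino-9-deoxy-epi-quinidine (commercial); which pseudoenantiomer gives 3R cannot be predicted with confidence, so it is assigned by a first small run.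

## Route

Step 1
Reactants: 1 5-bromo-2-hydroxybenzaldehyde; 2 3-chloro-3-methylbut-1-yne
Product: 3 5-bromo-2-[(2-methylbut-3-yn-2-yl)oxy]benzaldehyde
Conditions: K2CO3, KI (cat.), CuI (5 mol %), acetone, 60 °C
Reagents that add atoms: none
Why: Copper-assisted Williamson-type O-propargylation of the acidic salicylaldehyde phenol, the standard entry to aryl 1,1-dimethylpropargyl ethers; aldehyde and aryl bromide are inert.

Step 2
Reactants: 3 5-bromo-2-[(2-methylbut-3-yn-2-yl)oxy]benzaldehyde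
Product: 5 5-bromo-2-[(2-methylbut-3-yn-2-yl)oxy]phenol, via aryl formate 4 (not isolated)
Conditions: mCPBA, CH2Cl2, 0 °C to rt; aq. NaHCO3 wash; then K2CO3 (cat.), MeOH, rt
Reagents that add atoms: m-chloroperoxybenzoic acid (mCPBA), OOC(=O)c1cccc(Cl)c1
Why: Baeyer–Villiger (Dakin-type) oxidation in which the electron-rich ortho-alkoxyaryl group migrates, then methanolysis of the formate; the oxygen is installed now because the terminal alkyne tolerates the peracid whereas the later chromene olefin would not.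

Step 3
Reactants: 5 5-bromo-2-[(2-methylbut-3-yn-2-yl)oxy]phenol
Product: 6 {5-bromo-2-[(2-methylbut-3-yn-2-yl)oxy]phenoxy}tri(propan-2-yl)silane
Conditions: TIPSCl, imidazole, DMF, rt
Reagents that add atoms: chlorotri(propan-2-yl)silane (TIPSCl), CC(C)[Si](Cl)(C(C)C)C(C)C
Why: Standard phenol silylation; the aryl TIPS ether survives heat, alkoxide base and DDQ and leaves at the end under buffered fluoride.

Step 4
Reactants: 6 {5-bromo-2-[(2-methylbut-3-yn-2-yl)oxy]phenoxy}tri(propan-2-yl)silane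
Product: 7 [(6-bromo-2,2-dimethyl-2H-chromen-8-yl)oxy]tri(propan-2-yl)silane
Conditions: o-xylene, 140 °C, sealed tube
Reagents that add atoms: none
Why: Aromatic propargyl Claisen rearrangement ([3,3] shift to the only free ortho carbon, enolisation, 1,5-H shift, oxa-6π electrocyclisation) gives the 2,2-dimethyl-2H-chromene with bromine para to the ring oxygen by construction.

Step 5
Reactants: 8 1-(2,4-dihydroxy-6-methoxyphenyl)ethan-1-one
Product: 9 1-{2-hydroxy-6-methoxy-4-[(triisopropylsilyl)oxy]phenyl}ethan-1-one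
Conditions: TIPSCl (1.1 equiv), imidazole, CH2Cl2, 0 °C
Reagents that add atoms: chlorotri(propan-2-yl)silane (TIPSCl), CC(C)[Si](Cl)(C(C)C)C(C)C
Why: Selective silylation of the free 4-OH, because the 2-OH is tied up in a hydrogen bond to the acetyl carbonyl.

Step 6
Reactants: 9 1-{2-hydroxy-6-methoxy-4-[(triisopropylsilyl)oxy]phenyl}ethan-1-one
Product: 10 1-{2-methoxy-6-[(4-methoxybenzyl)oxy]-4-[(triisopropylsilyl)oxy]phenyl}ethan-1-one
Conditions: PMBCl, K2CO3, Bu4NI (cat.), dry acetone, reflux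
Reagents that add atoms: 4-methoxybenzyl chloride (PMBCl), COc1ccc(CCl)cc1
Why: Williamson etherification of the chelated phenol with a reactive benzylic halide; PMB is chosen because it comes off later under neutral oxidative conditions.

Step 7
Reactants: 10 1-{2-methoxy-6-[(4-methoxybenzyl)oxy]-4-[(triisopropylsilyl)oxy]phenyl}ethan-1-one; 7 [(6-bromo-2,2-dimethyl-2H-chromen-8-yl)oxy]tri(propan-2-yl)silane
Product: 11 2-{2,2-dimethyl-8-[(triisopropylsilyl)oxy]-2H-chromen-6-yl}-1-{2-methoxy-6-[(4-methoxybenzyl)oxy]-4-[(triisopropylsilyl)oxy]phenyl}ethan-1-one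
Conditions: Pd2(dba)3 (1.5 mol %), Xantphos (3.6 mol %), NaOtBu, toluene, 80 °C
Reagents that add atoms: none
Why: Palladium-catalysed α-arylation of a methyl ketone enolate (Buchwald–Hartwig type); the 2,6-disubstituted aryl ketone cannot self-condense, the wide-bite-angle ligand favours mono-arylation, and the hindered cis chromene olefin does not compete by Heck insertion.

Step 8
Reactants: 11 2-{2,2-dimethyl-8-[(triisopropylsilyl)oxy]-2H-chromen-6-yl}-1-{2-methoxy-6-[(4-methoxybenzyl)oxy]-4-[(triisopropylsilyl)oxy]phenyl}ethan-1-one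
Product: 12 2-{2,2-dimethyl-8-[(triisopropylsilyl)oxy]-2H-chromen-6-yl}-1-{2-methoxy-6-[(4-methoxybenzyl)oxy]-4-[(triisopropylsilyl)oxy]phenyl}prop-2-en-1-one
Conditions: (CH2O)n (3 equiv), piperidine (0.2 equiv), AcOH (0.2 equiv), 1,4-dioxane, 80 °C
Reagents that add atoms: paraformaldehyde (formaldehyde), C=O
Why: Mannich-type α-methylenation of the doubly activated benzylic methylene (aminomethylation then elimination), a standard route from deoxybenzoins to 1,2-diarylpropenones; no free phenol is present, so the enone cannot cyclise.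

Step 9
Reactants: 12 2-{2,2-dimethyl-8-[(triisopropylsilyl)oxy]-2H-chromen-6-yl}-1-{2-methoxy-6-[(4-methoxybenzyl)oxy]-4-[(triisopropylsilyl)oxy]phenyl}prop-2-en-1-one
Product: 13 2-{2,2-dimethyl-8-[(triisopropylsilyl)oxy]-2H-chromen-6-yl}-1-{2-hydroxy-6-methoxy-4-[(triisopropylsilyl)oxy]phenyl}prop-2-en-1-one
Conditions: DDQ (1.3 equiv), CH2Cl2/pH 7 buffer 10:1, 0 °C; cold neutral work-up, short neutral silica plug, used the same day
Reagents that add atoms: none
Why: Oxidative PMB ether cleavage (benzylic hydride abstraction by DDQ, hydrolysis of the oxocarbenium ion) frees the 2'-phenol without acid or base, so it stays hydrogen-bonded to the ketone and does not add to the enone; the 2,2-disubstituted chromene has no abstractable hydride and the TIPS ethers are inert.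

Step 10
Reactants: 13 2-{2,2-dimethyl-8-[(triisopropylsilyl)oxy]-2H-chromen-6-yl}-1-{2-hydroxy-6-methoxy-4-[(triisopropylsilyl)oxy]phenyl}prop-2-en-1-one
Product: 15 (3R)-7-hydroxy-3-(8-hydroxy-2,2-dimethyl-2H-chromen-6-yl)-5-methoxy-2,3-dihydro-4H-chromen-4-one, via bis-TIPS isoflavanone 14 (not isolated)
Conditions: catalyst Q (10 mol %, the appropriate pseudoenantiomer), 4 Å MS, toluene, −40 °C; then AcOH (5 equiv), TBAF (2.5 equiv), THF, 0 °C
Reagents that add atoms: none
Why: Proposed new method: a catalytic enantioselective 6-endo oxa-Michael addition/protonation cascade that closes ring C through the O1–C2 bond; the quinuclidine nitrogen of Q takes the proton of the 2'-OH while the squaramide N–H pair binds the ketone oxygen of the s-trans acrylophenone, the phenoxide adds to the unsubstituted CH2 terminus, and the squaramide-bound cyclic enolate is protonated at C3 on its Si face (priorities C4 > C2 > C1') by the quinuclidinium N–H held over that face, which sets 3R under kinetic control; the uncatalysed closure is slow because the phenol is hydrogen-bonded to the carbonyl and points away from the CH2, the weakly basic catalyst at −40 °C should not re-enolise the product, and acetic acid then silences the amine so that buffered fluoride removes both TIPS groups without base; the closest known reaction types are cinchona-base tandem conjugate addition/enantioselective protonation of α-substituted Michael acceptors and amine–thiourea oxa-Michael closures to flavanones, neither of which, to my knowledge, has been shown for 2-aryl-1-(2-hydroxyaryl)prop-2-en-1-ones.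

## Compound list

1 | 5-bromo-2-hydroxybenzaldehyde | O=Cc1cc(Br)ccc1O | starting material
2 | 3-chloro-3-methylbut-1-yne | CC(C)(Cl)C#C | starting material
3 | 5-bromo-2-[(2-methylbut-3-yn-2-yl)oxy]benzaldehyde | O=Cc1cc(Br)ccc1OC(C)(C)C#C | intermediate
4 | 5-bromo-2-[(2-methylbut-3-yn-2-yl)oxy]phenyl formate | O=COc1cc(Br)ccc1OC(C)(C)C#C | intermediate (not isolated)
5 | 5-bromo-2-[(2-methylbut-3-yn-2-yl)oxy]phenol | Oc1cc(Br)ccc1OC(C)(C)C#C | intermediate
6 | {5-bromo-2-[(2-methylbut-3-yn-2-yl)oxy]phenoxy}tri(propan-2-yl)silane | CC(C)[Si](Oc1cc(Br)ccc1OC(C)(C)C#C)(C(C)C)C(C)C | intermediate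
7 | [(6-bromo-2,2-dimethyl-2H-chromen-8-yl)oxy]tri(propan-2-yl)silane | CC(C)[Si](Oc1cc(Br)cc2C=CC(C)(C)Oc12)(C(C)C)C(C)C | intermediate
8 | 1-(2,4-dihydroxy-6-methoxyphenyl)ethan-1-one | CC(=O)c1c(O)cc(O)cc1OC | starting material
9 | 1-{2-hydroxy-6-methoxy-4-[(triisopropylsilyl)oxy]phenyl}ethan-1-one | CC(=O)c1c(O)cc(O[Si](C(C)C)(C(C)C)C(C)C)cc1OC | intermediate
10 | 1-{2-methoxy-6-[(4-methoxybenzyl)oxy]-4-[(triisopropylsilyl)oxy]phenyl}ethan-1-one | CC(=O)c1c(OCc2ccc(OC)cc2)cc(O[Si](C(C)C)(C(C)C)C(C)C)cc1OC | intermediate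
11 | 2-{2,2-dimethyl-8-[(triisopropylsilyl)oxy]-2H-chromen-6-yl}-1-{2-methoxy-6-[(4-methoxybenzyl)oxy]-4-[(triisopropylsilyl)oxy]phenyl}ethan-1-one | O=C(Cc1cc(O[Si](C(C)C)(C(C)C)C(C)C)c2OC(C)(C)C=Cc2c1)c1c(OCc2ccc(OC)cc2)cc(O[Si](C(C)C)(C(C)C)C(C)C)cc1OC | intermediate
12 | 2-{2,2-dimethyl-8-[(triisopropylsilyl)oxy]-2H-chromen-6-yl}-1-{2-methoxy-6-[(4-methoxybenzyl)oxy]-4-[(triisopropylsilyl)oxy]phenyl}prop-2-en-1-one | C=C(c1cc(O[Si](C(C)C)(C(C)C)C(C)C)c2OC(C)(C)C=Cc2c1)C(=O)c1c(OCc2ccc(OC)cc2)cc(O[Si](C(C)C)(C(C)C)C(C)C)cc1OC | intermediate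
13 | 2-{2,2-dimethyl-8-[(triisopropylsilyl)oxy]-2H-chromen-6-yl}-1-{2-hydroxy-6-methoxy-4-[(triisopropylsilyl)oxy]phenyl}prop-2-en-1-one | C=C(c1cc(O[Si](C(C)C)(C(C)C)C(C)C)c2OC(C)(C)C=Cc2c1)C(=O)c1c(O)cc(O[Si](C(C)C)(C(C)C)C(C)C)cc1OC | intermediate
14 | (3R)-3-{2,2-dimethyl-8-[(triisopropylsilyl)oxy]-2H-chromen-6-yl}-5-methoxy-7-[(triisopropylsilyl)oxy]-2,3-dihydro-4H-chromen-4-one | COc1cc(O[Si](C(C)C)(C(C)C)C(C)C)cc2c1C(=O)[C@H](c1cc(O[Si](C(C)C)(C(C)C)C(C)C)c3c(c1)C=CC(C)(C)O3)CO2 | intermediate (not isolated)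
15 | (3R)-7-hydroxy-3-(8-hydroxy-2,2-dimethyl-2H-chromen-6-yl)-5-methoxy-2,3-dihydro-4H-chromen-4-one | COc1cc(O)cc2c1C(=O)[C@H](c1cc(O)c3c(c1)C=CC(C)(C)O3)CO2 | target

## Step count and risks

Total steps: 10. Longest linear sequence: 8 (steps 1, 2, 3, 4, 7, 8, 9, 10).

The three steps most likely to fail:

**Step 10 (the new step).** The risks are low enantioselectivity in the protonation, a racemic background closure, or erosion of the C3 centre by the amine. The fallback uses known chemistry and sets out from 13. A trace of Et3N in CH2Cl2 at rt closes 13 to the racemic 3-{2,2-dimethyl-8-[(triisopropylsilyl)oxy]-2H-chromen-6-yl}-5-methoxy-7-[(triisopropylsilyl)oxy]-2,3-dihydro-4H-chromen-4-one F1. Noyori transfer hydrogenation under dynamic kinetic resolution (RuCl[(R,R)-TsDPEN](p-cymene), HCO2H/Et3N, EtOAc, 40 °C; the amine keeps C3 of the ketone racemising while one enantiomer is reduced) gives the cis alcohol (3R,4R)-3-{2,2-dimethyl-8-[(triisopropylsilyl)oxy]-2H-chromen-6-yl}-5-methoxy-7-[(triisopropylsilyl)oxy]-3,4-dihydro-2H-chromen-4-ol F2; the other enantiomer of the complex is used if the sense is opposite. Dess–Martin periodinane in CH2Cl2 at 0 °C oxidises F2 without touching C3 and comes back to the route at 14, which is desilylated with TBAF/AcOH as in step 10.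

**Step 9.** DDQ may attack the electron-rich ring B, or 13 may close on handling. The fallback sets out from 9 and swaps the oxidatively removed PMB group for a chelation-cleaved acetal. MOMCl, i-Pr2NEt, CH2Cl2, 40 °C gives 1-{2-methoxy-6-(methoxymethoxy)-4-[(triisopropylsilyl)oxy]phenyl}ethan-1-one F3. α-Arylation with 7 as in step 7 gives 2-{2,2-dimethyl-8-[(triisopropylsilyl)oxy]-2H-chromen-6-yl}-1-{2-methoxy-6-(methoxymethoxy)-4-[(triisopropylsilyl)oxy]phenyl}ethan-1-one F4. Methylenation as in step 8 gives 2-{2,2-dimethyl-8-[(triisopropylsilyl)oxy]-2H-chromen-6-yl}-1-{2-methoxy-6-(methoxymethoxy)-4-[(triisopropylsilyl)oxy]phenyl}prop-2-en-1-one F5. MgBr2·OEt2 in Et2O/CH2Cl2 at 0 °C then cleaves only the MOM group that chelates with the ketone; the phenol is held as its magnesium chelate, which cannot reach the CH2, and a cold pH 6 work-up comes back to the route at 13.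

**Step 7.** The risks are a slow reaction of the hindered enolate, double arylation, or loss of the aryl silyl ethers to alkoxide. The fallback sets out from 10 and replaces the alkali enolate by a tin enolate under neutral conditions. KHMDS, THF, −78 °C, then Ac2O gives 1-{2-methoxy-6-[(4-methoxybenzyl)oxy]-4-[(triisopropylsilyl)oxy]phenyl}ethenyl acetate F6. Migita coupling of F6 with 7 (Bu3SnOMe, PdCl2[P(o-tol)3]2, toluene, 100 °C) comes back to the route at 11.

## Further compounds

F1 | step 10 | rac-3-{2,2-dimethyl-8-[(triisopropylsilyl)oxy]-2H-chromen-6-yl}-5-methoxy-7-[(triisopropylsilyl)oxy]-2,3-dihydro-4H-chromen-4-one | COc1cc(O[Si](C(C)C)(C(C)C)C(C)C)cc2c1C(=O)C(c1cc(O[Si](C(C)C)(C(C)C)C(C)C)c3c(c1)C=CC(C)(C)O3)CO2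
F2 | step 10 | (3R,4R)-3-{2,2-dimethyl-8-[(triisopropylsilyl)oxy]-2H-chromen-6-yl}-5-methoxy-7-[(triisopropylsilyl)oxy]-3,4-dihydro-2H-chromen-4-ol | COc1cc(O[Si](C(C)C)(C(C)C)C(C)C)cc2c1[C@H](O)[C@H](c1cc(O[Si](C(C)C)(C(C)C)C(C)C)c3c(c1)C=CC(C)(C)O3)CO2
F3 | step 9 | 1-{2-methoxy-6-(methoxymethoxy)-4-[(triisopropylsilyl)oxy]phenyl}ethan-1-one | CC(=O)c1c(OCOC)cc(O[Si](C(C)C)(C(C)C)C(C)C)cc1OC
F4 | step 9 | 2-{2,2-dimethyl-8-[(triisopropylsilyl)oxy]-2H-chromen-6-yl}-1-{2-methoxy-6-(methoxymethoxy)-4-[(triisopropylsilyl)oxy]phenyl}ethan-1-one | O=C(Cc1cc(O[Si](C(C)C)(C(C)C)C(C)C)c2OC(C)(C)C=Cc2c1)c1c(OCOC)cc(O[Si](C(C)C)(C(C)C)C(C)C)cc1OC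
F5 | step 9 | 2-{2,2-dimethyl-8-[(triisopropylsilyl)oxy]-2H-chromen-6-yl}-1-{2-methoxy-6-(methoxymethoxy)-4-[(triisopropylsilyl)oxy]phenyl}prop-2-en-1-one | C=C(c1cc(O[Si](C(C)C)(C(C)C)C(C)C)c2OC(C)(C)C=Cc2c1)C(=O)c1c(OCOC)cc(O[Si](C(C)C)(C(C)C)C(C)C)cc1OC
F6 | step 7 | 1-{2-methoxy-6-[(4-methoxybenzyl)oxy]-4-[(triisopropylsilyl)oxy]phenyl}ethenyl acetate | C=C(OC(C)=O)c1c(OCc2ccc(OC)cc2)cc(O[Si](C(C)C)(C(C)C)C(C)C)cc1OC
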